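Late in the grey run, the one with the lowest rival charge, target sinks from 74% at 4.00 d to 64% at 15.0 d, far slower than starting material fell at the start, to 21% by 0.333 d. So take the fast competition of partner and rival reagent for starting material as over, and read each peak as its outcome.

| flask | starting material | partner | rival reagent | remark | time |
|---|---|---|---|---|---|
| grey | 0.050 M | 0.95 equiv | 0.65 equiv | run made earlier |  |
| green | 0.050 M | 0.95 equiv | 2.6 equiv | run made earlier |  |
| amber | 0.10 M | 0.95 equiv | 1.3 equiv | run made earlier |  |
| flask | 0.050 M | 0.950 equiv | 1.30 equiv |  | 15 d |

- grey (time / d: target / %, starting material / %): 0.333: 61, 21; 0.625: 69, 11; 1.04: 72, 3; 2.00: 74, 0; 4.00: 74, 3; 8.00: 69, 0; 15.0: 64, 0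
- green (time / d: target / %, starting material / %): 0.333: 51, 7; 0.625: 55, 0; 1.04: 55, 0; 2.00: 53, 2; 4.00: 49, 0; 8.00: 42, 1; 15.0: 38, 3
- amber (time / d: target / %, starting material / %): 0.333: 64, 6; 0.833: 67, 2; 2.00: 59, 1; 6.00: 54, 0; 15.0: 45, 0

(readings scatter by 1.5 percentage points)

1. the moment within 15 d at which there is most target
2. the amount of target, in percent of the starting material charged, at that time

Two views stand at the board. The first copies amber: the flask has amber's equivalents, so it should show amber's peak, a reading of 67%, with amber's 0.833 d stretched by the concentration ratio to 1.67 d.

The second, which is my reckoning, looks at the split itself. Take the odds of target against the rest of the charge at the peak, and multiply them by rival reagent over partner, both as fractions of the charge. The grey peak gives 1.95 and the green peak 3.35, so this number rises with the rival charge. The flask's rival charge is the geometric mean of those two, so I take their geometric mean, 2.55, as the competition factor, a rough selectivity factor read from readings.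

For the flask the odds are then 1.87, a peak of 65.1%. The same mean of the first peak readings in grey and green puts the flask's peak near 1.12 d.

The forecast says 66.5% at 1.2 d, since “amber sets the yield”.

The flask gives 65.3% at 1.23 d; my factor had said 65.1%, and the mean of the peak readings 1.12 d. Copying amber is a view for flasks at amber's equivalents, as this flask is, and its stretched 1.67 d lies later than the flask's peak.

    starting material + partner → target (k = 0.0992 L mol⁻¹ min⁻¹)
    starting material + rival reagent → side product (k = 0.0276 L mol⁻¹ min⁻¹)
    starting material → decomposition product (k = 9.30 × 10⁻⁷ min⁻¹)
    partner + target → over-reaction product (k = 0.00192 L mol⁻¹ min⁻¹)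
    2 rival reagent → homo dimer (k = 0.0108 L mol⁻¹ min⁻¹)

In the flask, half the turnover of the side-product step up to 15 d is done by 0.0995 d, whereas at 0.0896 d target has a half-life of 8.3 d by the over-reaction step. At the best time the flask holds target 65.3% and side product 30.4%, against over-reaction product 3.06%.

Now the neighbour flask with partner raised to 1.60 equiv, where amber's equivalents no longer apply: the factor gives odds of 3.14, a peak of 75.8%. Computed, that neighbour peaks at 75.2%, and at the end it holds target 30.5% and over-reaction product 49.9%.

(The numbers in the tables were generated by integration from invented constants, noise included.)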